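The runs stem from a simulated flask with made-up constants; scatter was added.

The unit I reckoned in was the equivalent-minute: equivalents of J charged times minutes, for flasks with the same cG, taking each addition of J to run by that product while cJ stays near its charge.

in all of them: G 40 mM

| charge | J | remark | time |
|---|---|---|---|
| Thursday's | 1.5 equiv | run made earlier |  |
| Monday's | 9 equiv | run made earlier |  |
| gamma | 3.00 equiv |  | 15 min |
| epsilon | 2.00 equiv |  | 15 min |
| theta | 6.00 equiv |  | 15 min |
| alpha | 1.30 equiv |  | 15 min |

| run | time / min | Q / % | X / % |
|---|---|---|---|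
| Thursday's | 0.667 | 0 | 0 |
| Thursday's | 1.33 | 0.1 | 0 |
| Thursday's | 3.00 | 0.5 | 0 |
| Thursday's | 8.00 | 0.6 | 0 |
| Monday's | 2.00 | 0 | 0 |
| Monday's | 4.00 | 0.6 | 2.5 |
| Monday's | 6.00 | 1.1 | 8.1 |
| Monday's | 8.00 | 1.0 | 13.3 |

(each reading ± 0.5 percentage points)

* the flasks by share of Q in all that became Q or X, highest first, at 15 min (gamma / epsilon / theta / alpha)
* the same order at 1.5 min (gamma / epsilon / theta / alpha)
* the share of Q in all that became Q or X of the flask you put first, at 15 min
* the share of Q in all that became Q or X of the flask you put last, at 15 min

- the numbers in the tables scatter by 0.5 percentage points (one standard deviation)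

Thursday's Q reaches 0.6% against a scatter of 0.5 percentage points, so I read Monday's run. Between 4.00 min and 8.00 min, X gained 2.45 min⁻¹ of the Q standing, if X comes from Q. Q holds four J, so I took Q to rise at first as the fourth power of time and X, one J further on, as the fifth; then X/Q is that rate times time, over 5. X overtakes Q at the crossing time, which for alpha, scaled to its J, is 14.1 min, and the share is the crossing time over the crossing time plus t.

A flat Q from the start, at charged J, gives a floor of 15.8%. But alpha at 15 min has had the equivalent-minutes of Monday's 2.17 min, close to its 2.00 min reading of zero, so I took Q as still rising, which lifts the floor to 48.5%. Falling J delays the crossing: with cJ averaging 0.5 of its charge, my guess, the ceiling is 65.3%. Theta matches Monday's 10.0 min, beyond its last reading's share of 6.99%, so I put theta near that. In this reckoning, at one cG and one time, the share falls as equivalent-minutes grow, so I ordered the flasks by J.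

The forecast gave alpha > epsilon > gamma > theta at 15 min and alpha > epsilon > gamma > theta at 1.5 min, with 75% and 8%, holding that “Q's share falls as J rises”; its top lies above my ceiling.

The flasks gave alpha > epsilon > gamma > theta at 15 min and alpha > epsilon > gamma > theta at 1.5 min, with theta at 8.84%.

    G + J → E (k = 0.0270 M⁻¹ s⁻¹)
    J + E → D (k = 0.0460 M⁻¹ s⁻¹)
    J + D → Z (k = 0.00290 M⁻¹ s⁻¹)
    J + Z → Q (k = 0.0320 M⁻¹ s⁻¹)
    J + Q → X (k = 0.130 M⁻¹ s⁻¹)

Alpha gave 51.5%, inside my bracket, with Q 0.0980% beside X 0.0923%, so 15 min stood at about the crossing. For the neighbour, like alpha but with 0.520 equiv of J, I scaled the crossing time to 35.3 min. That gives a share of 70.2% at charged J and 82.5% with cJ at 0.5 of its charge. At 15 min that flask kept 35% of its J and gave 75.0%.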